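**Assumptions:** Kuwanon A as drawn has no stereocenters, so there is no enantiomer to set (the only transient stereocenter, C2 of ketoester 10, is destroyed in Step 6). The 4'-OH is carried as a MOM ether until the last step.

## Retrosynthetic overview
- Kuwanon A comes from a last-step MOM removal and cyclodehydration of the 2-hydroxyaryl 1,3-diketone or chromone (12).
- The chromone C-ring and the 5,7-dihydroxy A-ring form in one operation. Thermal, acid-free C-acylation of symmetric phloroglucinol (11) by an α-prenyl β-ketoester (10), via its acylketene, breaks the C3 symmetry of 11.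
- Ketoester 10 comes from C-prenylation of β-ketoester 8. Ketoester 8 comes from the aryl methyl ketone 6 by carbethoxylation.
- The 2,2-dimethylchromene ring is built first, by propargyl Claisen/6π cyclization of a 2-O-propargyl ether of 4-MOM-protected 2,4-dihydroxyacetophenone (1). The ortho position carrying the acetyl is blocked, so cyclization occurs only at C3.
- Ring order: B-ring pyran, then C-ring and A-ring together, then deprotection.

## Route

**Step 1**
Reactants: 1 (2,4-dihydroxyacetophenone); 2 (chloromethyl methyl ether)
Product: 3 (2-hydroxy-4-(methoxymethoxy)acetophenone)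
Conditions: MOMCl (1.0 equiv), i-Pr2NEt, CH2Cl2, 0 °C → rt
Reagents that add atoms: MOMCl, COCCl
Why: Regioselective mono-alkylation (protection) at the more acidic, unhindered 4-OH; the 2-OH is locked in a hydrogen bond to the ketone.

**Step 2**
Reactants: 3; 4 (3-chloro-3-methylbut-1-yne)
Product: 5 (2-(2-methylbut-3-yn-2-yloxy)-4-(MOMO)acetophenone)
Conditions: 4 (1.5 equiv), K2CO3, KI, CuI (cat.), DMF, 60 °C
Reagents that add atoms: 4, CC(C)(Cl)C#C
Why: Cu-assisted O-alkylation of the chelated phenoxide by a tertiary propargylic chloride (Godfrey-type aryl propargyl ether synthesis).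

**Step 3**
Reactants: 5
Product: 6 (1-[5-(methoxymethoxy)-2,2-dimethyl-2H-chromen-8-yl]ethan-1-one)
Conditions: PhNEt2, reflux (about 215 °C), 3 h, N2
Reagents that add atoms: none
Why: Aromatic propargyl Claisen [3,3] (transiently dearomatized allenyl dienone), then 1,5-H shift and 6π-oxa-electrocyclization. It is regiospecific because the other ortho carbon bears the acetyl, so the pyran closes at C3, between the two oxygens. This gives the B-ring pattern of the target.

**Step 4**
Reactants: 6; 7 (diethyl carbonate)
Product: 8 (ethyl 3-[5-(MOMO)-2,2-dimethylchromen-8-yl]-3-oxopropanoate)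
Conditions: NaH (3 equiv), (EtO)2CO (5 equiv), toluene, reflux, 3 h; quench with AcOH/aq. NH4Cl
Reagents that add atoms: diethyl carbonate, CCOC(=O)OCC
Why: Claisen-type carbethoxylation of the methyl ketone enolate (aroylacetate synthesis); the acetal and chromene alkene are base-stable.

**Step 5**
Reactants: 8; 9 (prenyl bromide)
Product: 10 (ethyl 2-[5-(MOMO)-2,2-dimethylchromene-8-carbonyl]-5-methylhex-4-enoate, racemic at C2)
Conditions: prenyl bromide (1.1 equiv), K2CO3, acetone, reflux, 6 h
Reagents that add atoms: 9, CC(C)=CCBr
Why: Soft C-alkylation of the stabilized β-ketoester enolate (SN2 at the primary allylic carbon) puts the future C3 prenyl group on the carbon that will become C3 of the flavone. The α-stereocenter is irrelevant because it is lost in Step 6.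

**Step 6 (key step)**
Reactants: 10; 11 (phloroglucinol)
Product: 12 (5,7-dihydroxy-2-[5-(MOMO)-2,2-dimethylchromen-8-yl]-3-prenylchromone)
Conditions: 11 (3 equiv), Ph2O, 195 °C, N2 sweep to remove EtOH/H2O, 1 h
Reagents that add atoms: none (11 is a reactant)
Why: Proposed new method: above 150 °C the α-substituted β-ketoester loses EtOH to give an α-oxoketene (acylketene). Phloroglucinol, acting through its enol/triketo tautomers, traps it. Any O-acylation is reversible through the ketene, while C-acylation is irreversible. This gives the 2-hydroxyaryl 1,3-diketone, which cyclodehydrates onto the electron-rich, deactivated aryl ketone to give the chromone rather than a Pechmann coumarin, which needs an electrophilic ketone and acid. Closest known reactions are the Simonis chromone synthesis, acylketene C-acylation of phenols, and the thermal phloroglucinol + ethyl benzoylacetate route to chrysin. Excess phloroglucinol suppresses bis-acylation. The 5,7-dihydroxy pattern and the C2-aryl/C3-prenyl connectivity are fixed in this one operation. Any uncyclized diketone is carried into Step 7.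

**Step 7**
Reactants: 12
Product: 13 (Kuwanon A)
Conditions: 1 M HCl, MeOH/THF (1:1), 40 °C, 4 h
Reagents that add atoms: none
Why: Acid hydrolysis of the MOM acetal frees the 4'-OH, and the same conditions cyclodehydrate any residual open diketone to the chromone; the chromene and prenyl alkenes tolerate dilute mild acid.

## Compound list
1 | 2,4-dihydroxyacetophenone | CC(=O)c1ccc(O)cc1O | starting material
2 | chloromethyl methyl ether | COCCl | starting material (reagent)
3 | 2-hydroxy-4-(methoxymethoxy)acetophenone | CC(=O)c1ccc(OCOC)cc1O | intermediate
4 | 3-chloro-3-methylbut-1-yne | CC(C)(Cl)C#C | starting material (reagent)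
5 | 2-(2-methylbut-3-yn-2-yloxy)-4-(MOMO)acetophenone | CC(=O)c1ccc(OCOC)cc1OC(C)(C)C#C | intermediate
6 | 1-[5-(MOMO)-2,2-dimethyl-2H-chromen-8-yl]ethanone | CC(=O)c1ccc(OCOC)c2C=CC(C)(C)Oc12 | intermediate
7 | diethyl carbonate | CCOC(=O)OCC | starting material (reagent)
8 | ethyl 3-[5-(MOMO)-2,2-dimethylchromen-8-yl]-3-oxopropanoate | CCOC(=O)CC(=O)c1ccc(OCOC)c2C=CC(C)(C)Oc12 | intermediate
9 | prenyl bromide | CC(C)=CCBr | starting material (reagent)
10 | ethyl 2-[5-(MOMO)-2,2-dimethylchromene-8-carbonyl]-5-methylhex-4-enoate (racemic at C2) | CCOC(=O)C(CC=C(C)C)C(=O)c1ccc(OCOC)c2C=CC(C)(C)Oc12 | intermediate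
11 | phloroglucinol | Oc1cc(O)cc(O)c1 | starting material
12 | 5,7-dihydroxy-2-[5-(MOMO)-2,2-dimethylchromen-8-yl]-3-prenylchromone | CC(C)=CCc1c(-c2ccc(OCOC)c3C=CC(C)(C)Oc23)oc2cc(O)cc(O)c2c1=O | intermediate
13 | Kuwanon A | CC(C)=CCc1c(-c2ccc(O)c3c2OC(C)(C)C=C3)oc2cc(O)cc(O)c2c1=O | target

## Totals
Total steps: 7. Longest linear sequence: 7 (1 → 3 → 5 → 6 → 8 → 10 → 12 → 13).

## Three steps most likely to fail
1. **Step 6 (acylketene annulation):** it may give coumarin or O-acyl products, or low conversion. Fallback: change the approach to a stepwise route. Build the 3-H flavone from 2-hydroxy-4,6-bis(MOMO)acetophenone and the B-ring aldehyde (Claisen–Schmidt, then I2/DMSO), iodinate C3 with NIS, and install the prenyl group by Pd-catalysed Negishi coupling with prenylzinc bromide.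
2. **Step 3 (Claisen/chromene formation on the acetyl-bearing, electron-poor aryl propargyl ether):** it may be sluggish, or the MOM group may fail at about 215 °C. Fallback: skip the propargyl ether. Use a phenylboronic acid-mediated ortho-annulation of the 4-OBn-2-hydroxyacetophenone with 3-methylbut-2-enal, in which the boronate templates attack at C3.
3. **Step 7 (MOM removal):** the acid may add MeOH to the chromene or isomerize the prenyl group. Fallback: use a 4-O-benzyl group from Step 1 (CsHCO3/BnBr selective alkylation) instead of MOM, and remove it non-reductively with BCl3/pentamethylbenzene at −78 °C.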